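**Retrosynthetic overview**
1. The target (ambuic acid) comes from a ketal- and ester-protected cis-epoxy alcohol, which comes from an epoxy ketone by hydride delivery anti to the epoxide, which in turn comes from a p-quinone monoketal by tartrate-mediated asymmetric nucleophilic epoxidation.
2. The quinone monoketal comes from a 2,3,5-trisubstituted phenol by oxidative dearomatisation in methanol.
3. Key step: the phenol ring is made by nickel-catalysed two-carbon ring expansion of a 3-substituted cyclobutenone with a conjugated enyne (C–C cleavage and alkyne insertion, four- to six-membered ring).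
4. The cyclobutenone comes from 3-ethoxycyclobutenone, allyl Grignard and methyl methacrylate (cross-metathesis); the enyne comes from hept-1-yne and a silyl propargyl ether.
5. Ring order: the bought four-membered ring is expanded to the six-membered carbocycle, and the oxirane is formed last.

The diisopropyl tartrate enantiomer that gives the (1R,6S)-epoxide in step 7 is assigned by the first run.

**Route**

Step 1
Reactants: 1 hept-1-yne
Product: 3 (E)-1-iodohept-1-ene, via alkenylzirconocene chloride 2 (not isolated)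
Conditions: Cp2Zr(H)Cl (1.1 equiv), THF, rt; then I2, 0 °C
Reagents that add atoms: iodine, [I][I]
Why: Hydrozirconation–iodination: syn addition of Zr–H places zirconium on the terminal carbon and iodinolysis of the alkenyl–Zr bond goes with retention, so only the (E)-iodide forms.

Step 2
Reactants: 3 (E)-1-iodohept-1-ene; 4 tert-butyldimethyl(prop-2-yn-1-yloxy)silane
Product: 5 tert-butyl-[(E)-dec-4-en-2-ynoxy]-dimethylsilane
Conditions: Pd(PPh3)2Cl2 (2 mol%), CuI (4 mol%), Et3N, THF, rt
Reagents that add atoms: none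
Why: Sonogashira coupling of an alkenyl iodide with a terminal alkyne keeps the (E)-geometry and tolerates the silyl ether.

Step 3
Reactants: 6 3-ethoxycyclobut-2-en-1-one; 7 allylmagnesium bromide
Product: 9 3-(prop-2-enyl)cyclobut-2-en-1-one, via magnesium alkoxide 8 (not isolated)
Conditions: Et2O, −78 °C; then 1 M HCl, 0 °C
Reagents that add atoms: water, O
Why: Stork–Danheiser-type alkoxyenone transposition: 1,2-addition of the Grignard reagent to the vinylogous ester, then acid ionisation of the tertiary allylic alcohol and hydrolysis of the oxocarbenium ion, gives the 3-substituted cyclobutenone.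

Step 4
Reactants: 9 3-(prop-2-enyl)cyclobut-2-en-1-one; 10 methyl methacrylate
Product: 11 methyl (E)-2-methyl-4-(3-oxocyclobut-1-en-1-yl)but-2-enoate
Conditions: 10 (6 equiv), second-generation Hoveyda–Grubbs catalyst (5 mol%), 1,4-benzoquinone (10 mol%), CH2Cl2, 40 °C
Reagents that add atoms: none
Why: Olefin cross-metathesis of the terminal allyl group with the 1,1-disubstituted acrylate gives the trisubstituted enoate with thermodynamic (E)-selectivity, while the electron-poor trisubstituted ring alkene should not engage the ruthenium carbene and benzoquinone suppresses Ru–H isomerisation of the skipped diene.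

Step 5
Reactants: 11 methyl (E)-2-methyl-4-(3-oxocyclobut-1-en-1-yl)but-2-enoate; 5 tert-butyl-[(E)-dec-4-en-2-ynoxy]-dimethylsilane
Product: 13 methyl (E)-4-[4-[[tert-butyl(dimethyl)silyl]oxymethyl]-3-[(E)-hept-1-enyl]-5-hydroxyphenyl]-2-methylbut-2-enoate, via cyclohexadienone 12 (not isolated)
Conditions: Ni(cod)2 (10 mol%), PCy3 (10 mol%), 5 (1.2 equiv), toluene, 0 °C to rt, slow addition of 11
Reagents that add atoms: none
Why: Proposed new method: a zerovalent-nickel-catalysed formal [4+2] ring expansion of a 3-substituted cyclobutenone by a conjugated 1,3-enyne, in which the PCy3–nickel–enyne complex joins the strained acyl carbon to the alkyne carbon remote from the alkene (the alkenyl-bearing carbon stays on nickel as an eta-3 dienyl unit), the acyl–C(sp3) bond of the four-membered ring is cut by strain-driven beta-carbon elimination, C(sp3)–C(sp2) reductive elimination closes dienone 12 and tautomerisation gives phenol 13 with the silyloxymethyl group ortho and the heptenyl group meta to the hydroxyl; the closest known reactions are the Ni(cod)2-catalysed phenol synthesis from cyclobutenones and simple alkynes, the nickel-catalysed alkyne insertion into cyclobutanones and the alkene-directed regiocontrol of nickel-catalysed carbonyl–enyne couplings, and no stereocentre is formed.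

Step 6
Reactants: 13 methyl (E)-4-[4-[[tert-butyl(dimethyl)silyl]oxymethyl]-3-[(E)-hept-1-enyl]-5-hydroxyphenyl]-2-methylbut-2-enoate
Product: 17 methyl (E)-4-[5-[(E)-hept-1-enyl]-4-(hydroxymethyl)-6,6-dimethoxy-3-oxocyclohexa-1,4-dien-1-yl]-2-methylbut-2-enoate, via methoxy dienone 14 (not isolated), via methoxyphenol 15 (not isolated), via silyl ketal 16 (not isolated)
Conditions: PhI(OAc)2 (2.2 equiv), MeOH, 0 °C; then CSA (20 mol%), rt
Reagents that add atoms: methanol, CO
Why: Two successive oxidative dearomatisations by the trivalent-iodine reagent with methanol capture at the free para carbon (phenol to para-methoxyphenol to para-quinone monoketal), then acid-catalysed methanolysis of the primary silyl ether in the same flask, in which the dimethyl ketal is stable because the medium is dry methanol.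

Step 7
Reactants: 17 methyl (E)-4-[5-[(E)-hept-1-enyl]-4-(hydroxymethyl)-6,6-dimethoxy-3-oxocyclohexa-1,4-dien-1-yl]-2-methylbut-2-enoate
Product: 18 methyl (E)-4-[(1R,6S)-3-[(E)-hept-1-enyl]-4-(hydroxymethyl)-2,2-dimethoxy-5-oxo-7-oxabicyclo[4.1.0]hept-3-en-1-yl]-2-methylbut-2-enoate
Conditions: Ph3COOH (3 equiv), NaHMDS (2.5 equiv), diisopropyl tartrate (1.2 equiv) of the enantiomeric series that gives the (1R,6S)-epoxide, 4 Å MS, toluene, −50 °C; aq. NH4Cl
Reagents that add atoms: trityl hydroperoxide, OOC(c1ccccc1)(c1ccccc1)c1ccccc1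
Why: Tartrate-mediated asymmetric Weitz–Scheffer epoxidation: the sodium alkoxide of the hydroxymethyl group and the tartrate form a chiral aggregate that delivers trityl peroxide to one face of the less substituted enone alkene, and closure of the peroxy enolate sets both epoxide centres (1R,6S) in one event.

Step 8
Reactants: 18 methyl (E)-4-[(1R,6S)-3-[(E)-hept-1-enyl]-4-(hydroxymethyl)-2,2-dimethoxy-5-oxo-7-oxabicyclo[4.1.0]hept-3-en-1-yl]-2-methylbut-2-enoate
Product: 19 methyl (E)-4-[(1R,5R,6R)-3-[(E)-hept-1-enyl]-5-hydroxy-4-(hydroxymethyl)-2,2-dimethoxy-7-oxabicyclo[4.1.0]hept-3-en-1-yl]-2-methylbut-2-enoate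
Conditions: NaBH4 (1.2 equiv), CeCl3·7H2O (1.2 equiv), MeOH, −78 °C
Reagents that add atoms: none
Why: Luche 1,2-reduction in which hydride adds to the face opposite the adjacent epoxide C–O bond (polar Felkin–Anh and steric control on the nearly flat ring), so the new hydroxyl is cis to the epoxide oxygen (5R) and the ester and ketal are untouched.

Step 9
Reactants: 19 methyl (E)-4-[(1R,5R,6R)-3-[(E)-hept-1-enyl]-5-hydroxy-4-(hydroxymethyl)-2,2-dimethoxy-7-oxabicyclo[4.1.0]hept-3-en-1-yl]-2-methylbut-2-enoate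
Product: 21 (E)-4-[(1R,5R,6R)-3-[(E)-hept-1-enyl]-5-hydroxy-4-(hydroxymethyl)-2-oxo-7-oxabicyclo[4.1.0]hept-3-en-1-yl]-2-methylbut-2-enoic acid (ambuic acid), via lithium carboxylate 20 (not isolated)
Conditions: LiOH·H2O (3 equiv), THF/H2O 3:1, rt; then TFA to pH 1, 0 °C to rt
Reagents that add atoms: lithium hydroxide, [Li+].[OH-]; water, O
Why: Ester saponification is run while the base-sensitive epoxy ketone is still masked as its ketal (the cis epoxy alcohol cannot undergo Payne rearrangement), and acid hydrolysis of the dimethyl ketal in the same flask then releases the conjugated ketone without touching any stereocentre.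

**Compound list**
1 | hept-1-yne | CCCCCC#C | starting material
2 | chloridobis(cyclopentadienyl)[(E)-hept-1-enyl]zirconium (cyclopentadienyl rings drawn sigma-bound) | CCCCC/C=C/[Zr](Cl)(C1C=CC=C1)C1C=CC=C1 | intermediate
3 | (E)-1-iodohept-1-ene | CCCCC/C=C/I | intermediate
4 | tert-butyldimethyl(prop-2-yn-1-yloxy)silane (silyl ether of propargyl alcohol) | C#CCO[Si](C)(C)C(C)(C)C | starting material
5 | tert-butyl-[(E)-dec-4-en-2-ynoxy]-dimethylsilane | CCCCC/C=C/C#CCO[Si](C)(C)C(C)(C)C | intermediate
6 | 3-ethoxycyclobut-2-en-1-one | CCOC1=CC(=O)C1 | starting material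
7 | allylmagnesium bromide | C=CC[Mg]Br | starting material
8 | bromomagnesium 3-ethoxy-1-(prop-2-enyl)cyclobut-2-en-1-olate | C=CCC1(O[Mg]Br)C=C(OCC)C1 | intermediate
9 | 3-(prop-2-enyl)cyclobut-2-en-1-one | C=CCC1=CC(=O)C1 | intermediate
10 | methyl methacrylate (methyl 2-methylprop-2-enoate) | C=C(C)C(=O)OC | starting material
11 | methyl (E)-2-methyl-4-(3-oxocyclobut-1-en-1-yl)but-2-enoate | COC(=O)/C(C)=C/CC1=CC(=O)C1 | intermediate
12 | methyl (E)-4-[4-[[tert-butyl(dimethyl)silyl]oxymethyl]-5-[(E)-hept-1-enyl]-3-oxocyclohexa-1,4-dien-1-yl]-2-methylbut-2-enoate | CCCCC/C=C/C1=C(CO[Si](C)(C)C(C)(C)C)C(=O)C=C(C/C=C(\C)C(=O)OC)C1 | intermediate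
13 | methyl (E)-4-[4-[[tert-butyl(dimethyl)silyl]oxymethyl]-3-[(E)-hept-1-enyl]-5-hydroxyphenyl]-2-methylbut-2-enoate | CCCCC/C=C/c1cc(C/C=C(\C)C(=O)OC)cc(O)c1CO[Si](C)(C)C(C)(C)C | intermediate
14 | methyl (E)-4-[4-[[tert-butyl(dimethyl)silyl]oxymethyl]-5-[(E)-hept-1-enyl]-6-methoxy-3-oxocyclohexa-1,4-dien-1-yl]-2-methylbut-2-enoate (racemic) | CCCCC/C=C/C1=C(CO[Si](C)(C)C(C)(C)C)C(=O)C=C(C/C=C(\C)C(=O)OC)C1OC | intermediate
15 | methyl (E)-4-[4-[[tert-butyl(dimethyl)silyl]oxymethyl]-3-[(E)-hept-1-enyl]-5-hydroxy-2-methoxyphenyl]-2-methylbut-2-enoate | CCCCC/C=C/c1c(OC)c(C/C=C(\C)C(=O)OC)cc(O)c1CO[Si](C)(C)C(C)(C)C | intermediate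
16 | methyl (E)-4-[4-[[tert-butyl(dimethyl)silyl]oxymethyl]-5-[(E)-hept-1-enyl]-6,6-dimethoxy-3-oxocyclohexa-1,4-dien-1-yl]-2-methylbut-2-enoate | CCCCC/C=C/C1=C(CO[Si](C)(C)C(C)(C)C)C(=O)C=C(C/C=C(\C)C(=O)OC)C1(OC)OC | intermediate
17 | methyl (E)-4-[5-[(E)-hept-1-enyl]-4-(hydroxymethyl)-6,6-dimethoxy-3-oxocyclohexa-1,4-dien-1-yl]-2-methylbut-2-enoate | CCCCC/C=C/C1=C(CO)C(=O)C=C(C/C=C(\C)C(=O)OC)C1(OC)OC | intermediate
18 | methyl (E)-4-[(1R,6S)-3-[(E)-hept-1-enyl]-4-(hydroxymethyl)-2,2-dimethoxy-5-oxo-7-oxabicyclo[4.1.0]hept-3-en-1-yl]-2-methylbut-2-enoate | CCCCC/C=C/C1=C(CO)C(=O)[C@H]2O[C@@]2(C/C=C(\C)C(=O)OC)C1(OC)OC | intermediate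
19 | methyl (E)-4-[(1R,5R,6R)-3-[(E)-hept-1-enyl]-5-hydroxy-4-(hydroxymethyl)-2,2-dimethoxy-7-oxabicyclo[4.1.0]hept-3-en-1-yl]-2-methylbut-2-enoate | CCCCC/C=C/C1=C(CO)[C@@H](O)[C@H]2O[C@@]2(C/C=C(\C)C(=O)OC)C1(OC)OC | intermediate
20 | lithium (E)-4-[(1R,5R,6R)-3-[(E)-hept-1-enyl]-5-hydroxy-4-(hydroxymethyl)-2,2-dimethoxy-7-oxabicyclo[4.1.0]hept-3-en-1-yl]-2-methylbut-2-enoate | CCCCC/C=C/C1=C(CO)[C@@H](O)[C@H]2O[C@@]2(C/C=C(\C)C(=O)[O-])C1(OC)OC.[Li+] | intermediate
21 | (E)-4-[(1R,5R,6R)-3-[(E)-hept-1-enyl]-5-hydroxy-4-(hydroxymethyl)-2-oxo-7-oxabicyclo[4.1.0]hept-3-en-1-yl]-2-methylbut-2-enoic acid (ambuic acid) | CCCCC/C=C/C1=C(CO)[C@@H](O)[C@H]2O[C@@]2(C/C=C(\C)C(=O)O)C1=O | target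

**Step count and risks**

Total step count: 9. Longest linear sequence: 7 (steps 3 to 9; the enyne arm, steps 1 and 2, joins at step 5).

Most likely to fail, step 5 (the proposed ring expansion). If the alkyne inserts first into the Ni–C(sp3) bond of a ring-opened nickelacycle, the regioisomeric phenol (heptenyl ortho to the hydroxyl) results; alkyne oligomerisation is the other danger. The fallback uses known chemistry, sets out from 11 and comes back at 13. Conjugate reduction of the cyclobutenone with [(Ph3P)CuH]6 (toluene, rt) gives methyl (E)-2-methyl-4-(3-oxocyclobutyl)but-2-enoate F1. The established Ni(cod)2/PCy3 insertion of an alkyne into a cyclobutanone (toluene, 100 °C), run with 5, goes by carbonyl–alkyne oxidative cyclisation and beta-carbon elimination, for which the enyne regiochemistry is well documented (carbonyl carbon to the alkyne carbon remote from the alkene). It gives methyl (E)-4-[4-[[tert-butyl(dimethyl)silyl]oxymethyl]-3-[(E)-hept-1-enyl]-5-oxocyclohex-3-en-1-yl]-2-methylbut-2-enoate F2, racemic at a centre that is destroyed next. Aerobic dehydrogenation (Pd(O2CCF3)2, 2-(dimethylamino)pyridine, TsOH, O2, DMSO, 80 °C) aromatises F2 to 13.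

Second, step 4 (cross-metathesis on the cyclobutenone). The strained enone may ring-open on the ruthenium carbene, or the skipped diene may slip into conjugation. The fallback sets out from 9 and comes back at 13: the allyl group is carried through the nickel ring expansion of step 5 with 5 to give 2-[[tert-butyl(dimethyl)silyl]oxymethyl]-3-[(E)-hept-1-enyl]-5-(prop-2-enyl)phenol F3. The metathesis with 10 is then run on this robust allylarene, where the terminal alkene reacts much faster than the internal, ortho-flanked styrenyl alkene.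

Third, step 7 (asymmetric epoxidation). The enantiomeric excess may be low, or the side-chain methylene may be deprotonated. The fallback sets out from 17 and comes back at 18: racemic Weitz–Scheffer epoxidation (tBuOOH, DBU, CH2Cl2, 0 °C) gives 18 together with its enantiomer, methyl (E)-4-[(1S,6R)-3-[(E)-hept-1-enyl]-4-(hydroxymethyl)-2,2-dimethoxy-5-oxo-7-oxabicyclo[4.1.0]hept-3-en-1-yl]-2-methylbut-2-enoate F4. The two are separated by preparative chiral-phase supercritical-fluid chromatography, and 18 goes on to step 8.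

Further compounds
F1 | step 5 | methyl (E)-2-methyl-4-(3-oxocyclobutyl)but-2-enoate | COC(=O)/C(C)=C/CC1CC(=O)C1
F2 | step 5 | methyl (E)-4-[4-[[tert-butyl(dimethyl)silyl]oxymethyl]-3-[(E)-hept-1-enyl]-5-oxocyclohex-3-en-1-yl]-2-methylbut-2-enoate (racemic) | CCCCC/C=C/C1=C(CO[Si](C)(C)C(C)(C)C)C(=O)CC(C/C=C(\C)C(=O)OC)C1
F3 | step 4 | 2-[[tert-butyl(dimethyl)silyl]oxymethyl]-3-[(E)-hept-1-enyl]-5-(prop-2-enyl)phenol | CCCCC/C=C/c1cc(CC=C)cc(O)c1CO[Si](C)(C)C(C)(C)C
F4 | step 7 | methyl (E)-4-[(1S,6R)-3-[(E)-hept-1-enyl]-4-(hydroxymethyl)-2,2-dimethoxy-5-oxo-7-oxabicyclo[4.1.0]hept-3-en-1-yl]-2-methylbut-2-enoate | CCCCC/C=C/C1=C(CO)C(=O)[C@@H]2O[C@]2(C/C=C(\C)C(=O)OC)C1(OC)OC
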